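**Retrosynthetic overview**

1. Last bond: the aryl ketone C–C bond, made by ortho C-acylation of a pentasubstituted benzoate (its one free ring carbon lies between OH and OMe) with the (1R,6R)-cyclohexene acid chloride, without protecting groups.
2. Side chain: sp2–sp3 coupling at a C3–C4 enol triflate, whose position is fixed by conjugate reduction of a 4-oxocyclohex-2-ene ester (from allylic oxidation).
3. Key disconnection: the cyclohexene comes from ring contraction of a seven-membered ring. An oxidative 1,2-vinyl shift turns a silyl dienol ether into the trans-6-phenylcyclohex-2-ene-1-carboxylate; the phenyl centre is set one step earlier by rhodium-catalysed asymmetric phenyl addition to a cycloheptadienone.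
4. Benzoate: built from two acyclic pieces by double C-acylation (3 + 3) of a β-methoxycrotonate dienolate with a methylmalonyl unit.
5. Ring order: seven-membered carbocycle (bought) → cyclohexene (contraction, step 3); benzene ring (step 9, separate branch); the two are joined in step 10.

Assumption: every purchased building block is taken as a catalogue item, and the facial sense of the rhodium step follows the published BINAP model for cycloalkenones.

**Route**

Step 1
Reactants: 1 cycloheptanone
Product: 2 cyclohepta-2,6-dien-1-one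
Conditions: IBX (2.5 equiv), fluorobenzene/DMSO (2:1), 75 °C
Reagents that add atoms: none
Why: Nicolaou IBX dehydrogenation of the ketone through its enol runs twice to the cross-conjugated dienone when 2.5 equivalents are used and the reaction is stopped before a third dehydrogenation to tropone; no stereocentre is formed.

Step 2
Reactants: 2 cyclohepta-2,6-dien-1-one; 3 phenylmagnesium bromide
Product: 5 trimethyl{[(3R)-3-phenylcyclohepta-1,6-dien-1-yl]oxy}silane, via phenylzinc chloride 4 (not isolated)
Conditions: 3, ZnCl2, THF, 0 °C; then 2, [RhCl((R)-BINAP)]2 (2 mol %), Me3SiCl (1.5 equiv), THF, 20 °C; non-aqueous work-up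
Reagents that add atoms: chlorotrimethylsilane, C[Si](C)(C)Cl
Why: Hayashi-type asymmetric 1,4-addition of an arylzinc chloride catalysed by a monovalent rhodium–BINAP complex: phenyl–rhodium adds to one enone face ((S)-BINAP is known to give (S)-3-arylcycloalkanones, so (R)-BINAP sets 3R here), and Me3SiCl traps the enolate as the regiodefined silyl enol ether, which also switches off a second addition.

Step 3
Reactants: 5 trimethyl{[(3R)-3-phenylcyclohepta-1,6-dien-1-yl]oxy}silane
Product: 7 methyl (1R,6R)-6-phenylcyclohex-2-ene-1-carboxylate, via iodanyl ketone 6 (not isolated)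
Conditions: PhI(OAc)2 (1.1 equiv), BF3·OEt2 (1.1 equiv), CH2Cl2, −78 °C; then MeOH/HC(OMe)3 (5:1), −78 → 0 °C
Reagents that add atoms: methanol, CO
Why: Proposed new method: the silyl enol ether attacks the BF3-activated trivalent iodine reagent at C2 (ring numbering of 5) anti to the neighbouring phenyl group to give α-iodanyl ketone 6, methanol then forms the hemiketal at C1, and its oxygen lone pair pushes the C7 vinyl carbon from C1 onto C2 with loss of iodobenzene (a semibenzilic, Favorskii-type 1,2-vinyl shift with inversion at C2), so the seven-membered ring contracts to the cyclohexene and the old carbonyl carbon becomes the ester trans to phenyl (1R,6R); the closest known reactions are the Tl(NO3)3- or PhI(OAc)2/acid-mediated oxidative ring contraction of cycloalkanones to cycloalkanecarboxylates and the iodane-mediated 1,2-aryl shift of aryl ketones in methanol/orthoformate, neither shown on a cross-conjugated silyl dienol ether with a migrating vinyl group.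

Step 4
Reactants: 7 methyl (1R,6R)-6-phenylcyclohex-2-ene-1-carboxylate
Product: 8 methyl (1R,6R)-4-oxo-6-phenylcyclohex-2-ene-1-carboxylate
Conditions: Rh2(cap)4 (dirhodium tetrakis(caprolactamate), 1 mol %), t-BuOOH (70% aq., 5 equiv), CH2Cl2, 25 °C
Reagents that add atoms: tert-butyl hydroperoxide, CC(C)(C)OO
Why: Doyle allylic oxidation: the electrophilic tert-butylperoxyl radical abstracts a hydridic C4–H and not the polarity-mismatched C1–H next to the ester, the allyl radical is trapped at its less hindered C4 end and the mixed peroxide collapses to the enone; C6 is untouched and C1 stays in its thermodynamic trans arrangement.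

Step 5
Reactants: 8 methyl (1R,6R)-4-oxo-6-phenylcyclohex-2-ene-1-carboxylate
Product: 10 methyl (1R,6R)-6-phenyl-4-{[(trifluoromethyl)sulfonyl]oxy}cyclohex-3-ene-1-carboxylate, via lithium enolate 9 (not isolated)
Conditions: LiBH(s-Bu)3 (1.05 equiv), THF, −78 °C; then Comins' reagent (1.1 equiv), −78 → 0 °C; aq. NH4Cl
Reagents that add atoms: Comins' reagent (N-(5-chloropyridin-2-yl)-1,1,1-trifluoro-N-[(trifluoromethyl)sulfonyl]methanesulfonamide), FC(F)(F)S(=O)(=O)N(c1ccc(Cl)cn1)S(=O)(=O)C(F)(F)F
Why: Conjugate reduction of the β-unsubstituted enone by LiBH(s-Bu)3 gives only the C3–C4 lithium enolate, and enolate O-sulfonylation locks that regiochemistry as the enol triflate; no stereocentre is touched.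

Step 6
Reactants: 10 methyl (1R,6R)-6-phenyl-4-{[(trifluoromethyl)sulfonyl]oxy}cyclohex-3-ene-1-carboxylate; 11 5-bromo-2-methylpent-2-ene
Product: 13 methyl (1R,6R)-4-(4-methylpent-3-en-1-yl)-6-phenylcyclohex-3-ene-1-carboxylate, via homoprenylmagnesium bromide 12 (not isolated)
Conditions: 11, Mg, THF, 25 °C; then 10, Fe(acac)3 (5 mol %), THF/NMP, −30 °C
Reagents that add atoms: none
Why: Fürstner iron-catalysed Kumada-type cross-coupling of an alkyl Grignard reagent with an enol triflate is faster at −30 °C than Grignard addition to the ester and places the side chain on the C3–C4 ring alkene.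

Step 7
Reactants: 13 methyl (1R,6R)-4-(4-methylpent-3-en-1-yl)-6-phenylcyclohex-3-ene-1-carboxylate
Product: 14 (1R,6R)-4-(4-methylpent-3-en-1-yl)-6-phenylcyclohex-3-ene-1-carboxylic acid
Conditions: LiOH (3 equiv), THF/MeOH/H2O (3:1:1), 40 °C; then 1 M HCl to pH 3, 0 °C
Reagents that add atoms: lithium hydroxide, [Li+].[OH-]
Why: Saponification of the methyl ester; the trans arrangement at C1/C6 is the thermodynamic one, so the base cannot erode it.

Step 8
Reactants: 15 methyl acetoacetate (methyl 3-oxobutanoate)
Product: 16 methyl (2E)-3-methoxybut-2-enoate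
Conditions: HC(OMe)3 (1.2 equiv), H2SO4 (cat.), MeOH, 25 °C
Reagents that add atoms: trimethyl orthoformate, COC(OC)OC
Why: Acid-catalysed enol ether formation from a β-keto ester with an orthoformate gives the conjugated (E)-β-methoxy enoate.

Step 9
Reactants: 16 methyl (2E)-3-methoxybut-2-enoate; 17 2-methylpropanedioyl dichloride (methylmalonyl dichloride)
Product: 20 methyl 2,4-dihydroxy-6-methoxy-3-methylbenzoate, via lithium dienolate 18 (not isolated), via keto acid chloride 19 (not isolated)
Conditions: LiN(i-Pr)2 (1.05 equiv), THF, −78 °C; add to 17, −78 °C; then LiN(SiMe3)2 (3 equiv), −78 → 25 °C; aq. NH4Cl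
Reagents that add atoms: none
Why: Vinylogous Claisen acylation of the extended lithium dienolate at its γ-carbon by one acyl chloride, then base-induced Dieckmann-type C-acylation at C2 by the second and tautomerisation to the arene; the methoxy group is carried in from 16, so the three ring oxygens never have to be told apart.

Step 10
Reactants: 14 (1R,6R)-4-(4-methylpent-3-en-1-yl)-6-phenylcyclohex-3-ene-1-carboxylic acid; 20 methyl 2,4-dihydroxy-6-methoxy-3-methylbenzoate
Product: 23 methyl 2,4-dihydroxy-6-methoxy-3-methyl-5-[(1R,6R)-4-(4-methylpent-3-en-1-yl)-6-phenylcyclohex-3-ene-1-carbonyl]benzoate, via acid chloride 21 (not isolated), via magnesium phenolate 22 (not isolated)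
Conditions: 14, 1-chloro-N,N,2-trimethylprop-1-en-1-amine (1.1 equiv), CH2Cl2, 0 °C; 20, EtMgBr (2.05 equiv), Et2O/toluene, 0 °C; combine, 25 °C; aq. NH4Cl
Reagents that add atoms: none
Why: Metal-template (Sartori-type) ortho C-acylation of a bromomagnesium phenolate by an acyl chloride, a Friedel–Crafts acylation run without free acid, attacks the only unsubstituted ring carbon (ortho to the 4-oxygen); the neutral conditions spare the acid-labile 1,5-diene, C6 is untouched and C1, now α to the ketone, rests in the trans arrangement (1R,6R).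

**Compound list**

1 | cycloheptanone | O=C1CCCCCC1 | starting material
2 | cyclohepta-2,6-dien-1-one | O=C1C=CCCC=C1 | intermediate
3 | phenylmagnesium bromide | Br[Mg]c1ccccc1 | starting material
4 | phenylzinc chloride | Cl[Zn]c1ccccc1 | intermediate
5 | trimethyl{[(3R)-3-phenylcyclohepta-1,6-dien-1-yl]oxy}silane | C[Si](C)(C)OC1=C[C@H](c2ccccc2)CCC=C1 | intermediate
6 | (2S,3S)-2-[acetoxy(phenyl)-λ3-iodanyl]-3-phenylcyclohept-6-en-1-one (iodine trans to phenyl) | O=C1C=CCC[C@@H](c2ccccc2)[C@@H]1I(OC(C)=O)c1ccccc1 | intermediate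
7 | methyl (1R,6R)-6-phenylcyclohex-2-ene-1-carboxylate | COC(=O)[C@@H]1C=CCC[C@H]1c1ccccc1 | intermediate
8 | methyl (1R,6R)-4-oxo-6-phenylcyclohex-2-ene-1-carboxylate | COC(=O)[C@@H]1C=CC(=O)C[C@H]1c1ccccc1 | intermediate
9 | lithium (4R,5R)-4-(methoxycarbonyl)-5-phenylcyclohex-1-en-1-olate | COC(=O)[C@@H]1CC=C([O-])C[C@H]1c1ccccc1.[Li+] | intermediate
10 | methyl (1R,6R)-6-phenyl-4-{[(trifluoromethyl)sulfonyl]oxy}cyclohex-3-ene-1-carboxylate | COC(=O)[C@@H]1CC=C(OS(=O)(=O)C(F)(F)F)C[C@H]1c1ccccc1 | intermediate
11 | 5-bromo-2-methylpent-2-ene | CC(C)=CCCBr | starting material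
12 | (4-methylpent-3-en-1-yl)magnesium bromide | CC(C)=CCC[Mg]Br | intermediate
13 | methyl (1R,6R)-4-(4-methylpent-3-en-1-yl)-6-phenylcyclohex-3-ene-1-carboxylate | COC(=O)[C@@H]1CC=C(CCC=C(C)C)C[C@H]1c1ccccc1 | intermediate
14 | (1R,6R)-4-(4-methylpent-3-en-1-yl)-6-phenylcyclohex-3-ene-1-carboxylic acid | OC(=O)[C@@H]1CC=C(CCC=C(C)C)C[C@H]1c1ccccc1 | intermediate
15 | methyl acetoacetate (methyl 3-oxobutanoate) | COC(=O)CC(C)=O | starting material
16 | methyl (2E)-3-methoxybut-2-enoate | CO/C(C)=C/C(=O)OC | intermediate
17 | 2-methylpropanedioyl dichloride | CC(C(Cl)=O)C(Cl)=O | starting material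
18 | lithium 1,3-dimethoxybuta-1,3-dien-1-olate | [Li+].[O-]C(OC)=CC(=C)OC | intermediate
19 | methyl (2E)-7-chloro-3-methoxy-6-methyl-5,7-dioxohept-2-enoate (C6 racemic) | COC(=O)/C=C(/OC)CC(=O)C(C)C(Cl)=O | intermediate
20 | methyl 2,4-dihydroxy-6-methoxy-3-methylbenzoate | COC(=O)c1c(O)c(C)c(O)cc1OC | intermediate
21 | (1R,6R)-4-(4-methylpent-3-en-1-yl)-6-phenylcyclohex-3-ene-1-carbonyl chloride | ClC(=O)[C@@H]1CC=C(CCC=C(C)C)C[C@H]1c1ccccc1 | intermediate
22 | methyl 2,4-bis[(bromomagnesio)oxy]-6-methoxy-3-methylbenzoate | COC(=O)c1c(O[Mg]Br)c(C)c(O[Mg]Br)cc1OC | intermediate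
23 | methyl 2,4-dihydroxy-6-methoxy-3-methyl-5-[(1R,6R)-4-(4-methylpent-3-en-1-yl)-6-phenylcyclohex-3-ene-1-carbonyl]benzoate | COC(=O)c1c(O)c(C)c(O)c(C(=O)[C@@H]2CC=C(CCC=C(C)C)C[C@H]2c2ccccc2)c1OC | target

**Step count and risks**

Total step count: 10. Longest linear sequence: 8 steps (steps 1–7, then step 10); the benzoate branch (steps 8–9) joins in step 10.

Three steps most likely to fail:

Step 3 (the new ring contraction). Methanol may displace the iodane at C2 (α-methoxylation) before the vinyl group shifts. The fallback uses known chemistry, Danheiser diazo transfer and photochemical Wolff ring contraction; it sets out from 5 and comes back at 7. K2CO3 in MeOH cleaves the silyl ether to (6R)-6-phenylcyclohept-2-en-1-one F1. LiN(SiMe3)2 and then CF3CO2CH2CF3 at −78 °C acylate the only sp3 α-carbon to give (6R)-6-phenyl-7-(2,2,2-trifluoroacetyl)cyclohept-2-en-1-one F2. MsN3 and Et3N in MeCN give (6S)-7-diazo-6-phenylcyclohept-2-en-1-one F3 (same spatial arrangement; the descriptor changes because the diazo carbon outranks phenyl). Irradiation at 300 nm in MeOH expels nitrogen, the vinyl carbon shifts to the carbene carbon, and methanol traps the vinylketene as ester 7. Any cis ester is equilibrated to trans with a trace of DBU at the stage of enone 8.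

Step 9 (one-pot benzoate annulation). The acid chloride may react at the α-carbon or at oxygen, or the second acylation may stall. The fallback uses known chemistry, a pyrone-to-phloroglucinol recyclisation; it sets out from 15 and comes back at 20. Dianion methylation (NaH, n-BuLi, MeI) gives methyl 3-oxopentanoate F4. Bought malonyl dichloride (ClC(=O)CC(Cl)=O) at 60 °C gives methyl 2-ethyl-4-hydroxy-6-oxo-6H-pyran-3-carboxylate F5. Me2SO4 and K2CO3 give methyl 2-ethyl-4-methoxy-6-oxo-6H-pyran-3-carboxylate F6. Mg(OMe)2 in boiling MeOH opens the lactone and recloses it by Claisen condensation of the ethyl CH2 onto the new ester, giving 20 as an isomer of F6. The methoxy group again ends next to the ester and the methyl between the two hydroxyls.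

Step 10 (C-acylation of the hindered, ester-bearing ring). O-acylation may win over C-acylation. The fallback is Steglich esterification followed by photo-Fries rearrangement; it sets out from 14 and 20 and comes back at 23. DCC and DMAP in CH2Cl2 acylate the free 4-OH (the 2-OH is hydrogen-bonded to the ester) to give methyl 2-hydroxy-6-methoxy-3-methyl-4-{[(1R,6R)-4-(4-methylpent-3-en-1-yl)-6-phenylcyclohex-3-ene-1-carbonyl]oxy}benzoate F7. Irradiation at 254 nm in MeCN/hexane moves the acyl group through a caged radical pair to the only free ortho carbon, giving 23 without acid.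

**Further compounds**

F1 | step 3 | (6R)-6-phenylcyclohept-2-en-1-one | O=C1C=CCC[C@@H](c2ccccc2)C1
F2 | step 3 | (6R)-6-phenyl-7-(2,2,2-trifluoroacetyl)cyclohept-2-en-1-one | O=C1C=CCC[C@@H](c2ccccc2)C1C(=O)C(F)(F)F
F3 | step 3 | (6S)-7-diazo-6-phenylcyclohept-2-en-1-one | O=C1C=CCC[C@@H](c2ccccc2)C1=[N+]=[N-]
F4 | step 9 | methyl 3-oxopentanoate | CCC(=O)CC(=O)OC
F5 | step 9 | methyl 2-ethyl-4-hydroxy-6-oxo-6H-pyran-3-carboxylate | CCC1=C(C(=O)OC)C(O)=CC(=O)O1
F6 | step 9 | methyl 2-ethyl-4-methoxy-6-oxo-6H-pyran-3-carboxylate | CCC1=C(C(=O)OC)C(OC)=CC(=O)O1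
F7 | step 10 | methyl 2-hydroxy-6-methoxy-3-methyl-4-{[(1R,6R)-4-(4-methylpent-3-en-1-yl)-6-phenylcyclohex-3-ene-1-carbonyl]oxy}benzoate | COC(=O)c1c(O)c(C)c(OC(=O)[C@@H]2CC=C(CCC=C(C)C)C[C@H]2c2ccccc2)cc1OC
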